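The vessel is a stirred flask of electrophile under a held gas, so nucleophile enters through the surface while free base goes in by portions.

the same everywhere: electrophile 0.024 M; gas 2.0 mM (held); time 2.0 min

| flask | free base | remark |
|---|---|---|
| epsilon | 0.300 equiv (in portions, 2) | the portions of free base follow each other after 30 s, the first at the start |
| eta | 1.00 equiv (in portions, 2) | the portions of free base follow each other after 30 s, the first at the start |
| zeta | 3.00 equiv (in portions, 2) | the portions of free base follow each other after 30 s, the first at the start |

1. amount of target at the end, in percent of the electrophile charged for epsilon, eta, zeta, in this order
2. how the row runs (rises, then falls / falls, then rises / hardly changes / rises all the way / falls all the way)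

- a species is counted by the electrophile in it: one self-condensation product counts as two
- for a step with 2 of a species take k times the square, and two of it per event
- at the start none of nucleophile is dissolved
- "hardly changes" means that all values lie within two and a half points (for a concentration: within two and a half percent of the largest)
- run time (epsilon): 2.0 min

    electrophile + nucleophile → acid set free + target (k1 = 44 M⁻¹ s⁻¹)
    nucleophile + acid set free ⇌ protonated nucleophile, settled at all times (K2 = 5.3 × 10⁵ M⁻¹)
    acid set free + free base ⇌ salt of the base, settled at all times (K3 = 69 M⁻¹)
    gas ⇌ nucleophile, rate k4*(csat - [nucleophile]) (k4 = 0.055 s⁻¹, csat = 2.0 mM)
    2 electrophile → self-condensation product (k5 = 0.012 M⁻¹ s⁻¹)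

Two chemists dispute the row, but they start from one comparison. Dissolved nucleophile has a half-life of 0.656 s against electrophile as charged, while transfer needs 18.2 s, so nucleophile stays far below 2.0 mM and transfer is the rate-limiting step. At full driving force, gas taken up by the end is 55.0 % of the charge, a ceiling that dissolved nucleophile lowers a little.

The first chemist says free base takes the acid set free, so each nucleophile becomes target, and zeta, with 3.00 equiv, ends near that 55.0 %. The second answers that the constant for acid on nucleophile is 7680 times that for acid on base, so each target costs a second nucleophile.

I side with the second. Then half of the supply passes through step 1, so free nucleophile is about 0.217 % of the charge with electrophile as charged, which takes 2.60 % off the driving force. My number is the two-per-target yield, the ceiling so lowered and divided by two, 26.8 %, and base does not enter it.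

The first chemist can object that base far outnumbers free nucleophile. The acid split, K3 times base over K2 times free nucleophile, is then 0.180 in zeta, the flask with the most base. That split is below one, so I expect a small rise towards zeta and a row near 26.8 %.

The forecast gives a spread where I give one figure, 26.9 %, 27.3 % and 28.1 %, with the shape hardly changes, and it also rests on “target ≈ half the gas taken up”.

The flask gives 27.0 %, 27.3 % and 28.2 %, with the shape hardly changes. The second view stands; the first keeps the region of an acid split above one, and the split reckoned for zeta, 0.180, lies below one.

In epsilon, transfer and step 1 ran in step while electrophile fell to 68.1 % of the charge, their turnovers reaching the mid-point at 0.997 min and 0.997 min, and target ended at 27.0 % against the two-per-target yield of 26.8 %, beside protonated nucleophile at 26.0 % of the charge. In zeta the same 26.8 % stands against 28.2 %, while salt of the base reached 2.95 % of the charge beside protonated nucleophile at 24.7 %, a ratio of 0.119.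

(The numbers of this flask were set for the occasion; no experiment stands behind them.)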